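At one temperature, over 54 min, I followed G in the runs below and had to say what the south run holds at that time.

| flask | J | Q | Z | time |
|---|---|---|---|---|
| south-east | 80.0 mM | 120 mM | 0.800 mM |  |
| north-west | 80.0 mM | 360 mM | 0.800 mM |  |
| west | 80.0 mM | 120 mM | 0.400 mM |  |
| east | 40.0 mM | 120 mM | 0.800 mM |  |
| south | 160 mM | 60.0 mM | 0.800 mM | 54 min |

| run | time / min | [G] / mM |
|---|---|---|
| south-east run | 6.8 | 29.4 |
| south-east run | 14 | 46.8 |
| south-east run | 20 | 55.9 |
| south-east run | 27 | 62.0 |
| south-east run | 34 | 66.9 |
| south-east run | 40 | 69.7 |
| south-east run | 47 | 72.2 |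
| south-east run | 54 | 73.7 |
| north-west run | 6.8 | 35.4 |
| north-west run | 14 | 56.4 |
| north-west run | 20 | 65.3 |
| north-west run | 27 | 72.4 |
| north-west run | 34 | 75.8 |
| north-west run | 40 | 77.1 |
| north-west run | 47 | 78.5 |
| north-west run | 54 | 79.4 |
| west run | 6.8 | 2.9 |
| west run | 14 | 5.0 |
| west run | 20 | 7.8 |
| west run | 27 | 9.9 |
| west run | 34 | 11.7 |
| west run | 40 | 13.7 |
| west run | 47 | 16.4 |
| west run | 54 | 17.7 |
| east run | 6.8 | 14.7 |
| east run | 14 | 23.8 |
| east run | 20 | 29.4 |
| east run | 27 | 33.5 |
| east run | 34 | 35.0 |
| east run | 40 | 37.1 |
| east run | 47 | 37.5 |
| east run | 54 | 38.4 |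

(scatter of a reading: 0.4 mM)

- Overall: J + Q -> G, with Z as catalyst.
- Constant volume, constant temperature.
- A reading of a species includes what of it is bound.
- An order is taken over about fifteen percent of the charge, up and down.

* reaction order in [Q] at the outset, round the charge of the south-east run, defined at two percent of the J turned into G
* reaction order in [Z] at the outset, round the charge of the south-east run, defined at two percent of the J turned into G
* G in the south run at 54 min, as a share of the J charged

1. I kept a ledger of Q for the south run. Each mole of G takes one mole of J and one of Q, so the Q charged is found either in G or still unreacted, and c(Q) falls by what c(G) gains.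

2. The south run charges 60.0 mM of Q against 160 mM of J, so Q is the limiting reagent. Here 37.5 % is the ceiling share, the smaller of the charges of J and Q over the J charged. At the ceiling, 100 mM of J is left over.

3. The ledger needs a speed. With J cut to half, the reading at 14 min stood at 59.5 % of the J charged in the east run against 58.5 % in the south-east run, so I took the rate as first order in J. Between 40 min and 54 min the south-east readings give a first-order constant of 0.0351 min⁻¹, with c(Q) at 46.3 mM at the end of that span.

4. The other runs end with more Q than the south-east run, so below that c(Q) I had no reading and assumed order one in Q. With c(J) held at its floor, Q in the south run decays with 0.0758 min⁻¹. Starting that decay from the charge and running it for 54 min, my estimate left 0.999 mM of Q, so my share was 36.9 %.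

5. The forecast gave 33.5 % for the south run, an order in Q of 0.4 and an order in Z of 2, with k against Q called “saturating and somewhat sigmoid”. My share stands above its share, and the two differ on how Q behaves below the readings.

The simulation gave 37.4 % for the south run, with orders 0.48 in Q and 2.5 in Z.

    2 Z ⇌ Z2, settled at all times (2490 L mol⁻¹)
    Z2 + J + Q → G + Z2 (7740 L² mol⁻² min⁻¹)
    Z + Yx → Qi
    Z + Q ⇌ ZQ, settled at all times (8.300 L mol⁻¹)

A fit in which the product kills the catalyst gave 34.8 % for the south run. The ceiling share of 37.5 % stands 0.10 percentage points above the result, so the ledger of the south run ends with 0.177 mM of Q outside G, free or as ZQ. In the east run J is the smaller charge, so the ceiling share is 100 %. The reading at 54 min stood at 96.0 % of it, with 81.6 mM of Q outside G.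

The data were computed for substances that don't exist.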